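**Strategy.** The target is a twofold-symmetric biquinone; each ring is numbered as a 2-hydroxy-3-methyl-1,4-benzoquinone with the ring–ring bond at C5 and the 2-(2-methoxyphenyl)ethyl chain at C6. Everything rests on disconnecting each ring between carbonyl carbon C1 (next to the hydroxylated C2) and C6. A Moore rearrangement of a squarate-derived 4-alkynyl-4-(tributylstannyloxy)cyclobutenone opens the four-membered ring to an alkynylvinylketene, closes the C1–C6 bond to the quinone and in the same operation moves tin from oxygen to C5, the carbon of the later biquinone bond. The precursor carries only the isopropoxy group, the methyl group and the arylbutynyl carbinol. Oxidative homocoupling of the stannylquinone and removal of the isopropyl groups finish the route.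

Key step: step 5

Assumption: the target is drawn without stereodescriptors, so the biquinone axis is taken as stereochemically undefined and no control of axial chirality is planned.

Step 1
Reactants: 1 trimethyl(prop-1-yn-1-yl)silane; 2 1-(chloromethyl)-2-methoxybenzene (2-methoxybenzyl chloride)
Product: 4 [4-(2-methoxyphenyl)but-1-yn-1-yl]trimethylsilane, via lithiated 1-(trimethylsilyl)propyne 3 (not isolated)
Conditions: n-BuLi, THF, −78 to −20 °C; then 2, −78 °C to rt
Reagents that add atoms: none
Why: The propargylic lithium reagent from 1 should displace the benzylic chloride in an SN2 reaction at its propargylic carbon, the silyl group suppressing allene formation (propargylic alkylation).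

Step 2
Reactants: 4 [4-(2-methoxyphenyl)but-1-yn-1-yl]trimethylsilane
Product: 5 1-(but-3-yn-1-yl)-2-methoxybenzene
Conditions: K2CO3 (cat.), MeOH, rt
Reagents that add atoms: none
Why: Methoxide-catalysed protodesilylation of an alkynylsilane is mild and should leave the aryl methyl ether untouched.

Step 3
Reactants: 5 1-(but-3-yn-1-yl)-2-methoxybenzene; 6 3,4-di(propan-2-yloxy)cyclobut-3-ene-1,2-dione (diisopropyl squarate)
Product: 9 4-[4-(2-methoxyphenyl)but-1-yn-1-yl]-2,3-di(propan-2-yloxy)-4-(trimethylsilyloxy)cyclobut-2-en-1-one, via lithium acetylide 7 (not isolated), via lithium alkoxide 8 (not isolated)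
Conditions: n-BuLi, THF, −78 °C; then 6, −78 °C; then TMSCl, −78 to 0 °C
Reagents that add atoms: chlorotrimethylsilane, C[Si](C)(C)Cl
Why: The lithium acetylide should add 1,2 to one of the two equivalent squarate carbonyl groups, and capping the tertiary alkoxide as its silyl ether ensures that only the carbinol made in step 4 can ionise (acetylide 1,2-addition and O-silylation; the new stereocentre is racemic and is erased in step 5).

Step 4
Reactants: 9 4-[4-(2-methoxyphenyl)but-1-yn-1-yl]-2,3-di(propan-2-yloxy)-4-(trimethylsilyloxy)cyclobut-2-en-1-one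
Product: 12 4-hydroxy-4-[4-(2-methoxyphenyl)but-1-yn-1-yl]-3-methyl-2-(propan-2-yloxy)cyclobut-2-en-1-one, via lithium methylcarbinolate 10 (not isolated), via silyl ether 11 (not isolated)
Conditions: MeLi, THF, −78 °C; TFAA, −78 °C; aq. NaHCO3 quench; crude in THF, TBAF, AcOH, 0 °C
Reagents that add atoms: methyllithium, [Li]C; water, O
Why: MeLi should add 1,2 to the remaining carbonyl group, trifluoroacetylation of the new alkoxide triggers ionisation to an isopropoxy-stabilised cyclobutenyl cation whose hydrolysis places the carbonyl group on the neighbouring carbon (1,3-carbonyl transposition of squarate adducts), and buffered fluoride then frees the propargylic alcohol without strong acid that could ionise it.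

Step 5
Reactants: 12 4-hydroxy-4-[4-(2-methoxyphenyl)but-1-yn-1-yl]-3-methyl-2-(propan-2-yloxy)cyclobut-2-en-1-one
Product: 15 2-[2-(2-methoxyphenyl)ethyl]-5-methyl-6-(propan-2-yloxy)-3-(tributylstannyl)cyclohexa-2,5-diene-1,4-dione, via stannyl ether 13 (not isolated), via alkynylvinylketene 14 (not isolated)
Conditions: Bu3SnOMe (1.1 equiv), PhMe, rt, MeOH removed in vacuo; then degassed p-xylene, 138 °C
Reagents that add atoms: tributyltin methoxide, CCCC[Sn](CCCC)(CCCC)OC
Why: Bu3SnOMe converts the tertiary alcohol into its stannyl ether, and on heating the cyclobutenone should undergo conrotatory 4π electrocyclic opening in which the oxygen donor turns outward and the alkynyl group inward, so that the ketene of 14 lies next to the alkyne. The ketene carbon (later C1) then bonds to the distal alkyne carbon (later C6) to give a six-membered diradical, an aryl σ radical at C5 beside an oxygen-centred radical, and the Bu3Sn group shifts from the C4 oxygen to C5, which releases the quinone. The closest known reaction type is the Moore rearrangement of 4-alkynyl-4-hydroxy-, 4-silyloxy- and 4-stannyloxycyclobutenones to benzoquinones. The one ring formed is closed in a 6-endo-dig mode at the alkyne, a diradical cycloaromatisation related to the Myers–Saito cyclisation. No stereocentre is created and the racemic carbinol centre is erased. The step needs six- over five-membered closure (quinone against alkylidenecyclopentenedione), which the plain alkyl terminus of the alkyne should secure because it cannot stabilise the exocyclic vinyl radical of the 5-exo path, and it needs tin at C5 only, which the intramolecular shift from the neighbouring oxygen secures.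

Step 6
Reactants: 15 2-[2-(2-methoxyphenyl)ethyl]-5-methyl-6-(propan-2-yloxy)-3-(tributylstannyl)cyclohexa-2,5-diene-1,4-dione (two molecules)
Product: 16 2,2'-bis[2-(2-methoxyphenyl)ethyl]-5,5'-dimethyl-4,4'-di(propan-2-yloxy)-[1,1'-bi(cyclohexa-1,4-diene)]-3,3',6,6'-tetrone
Conditions: PdCl2(MeCN)2 (10 mol %), CuCl2 (1 equiv per stannane), DMF, rt, Ar
Reagents that add atoms: none
Why: Two stannylquinone units should transmetalate to divalent palladium, reductive elimination forms the quinone–quinone bond and CuCl2 returns zerovalent palladium to the divalent state, a union of two carbons of like polarity (oxidative Stille-type homocoupling of alkenylstannanes).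

Step 7
Reactants: 16 2,2'-bis[2-(2-methoxyphenyl)ethyl]-5,5'-dimethyl-4,4'-di(propan-2-yloxy)-[1,1'-bi(cyclohexa-1,4-diene)]-3,3',6,6'-tetrone
Product: 17 4,4'-dihydroxy-2,2'-bis[2-(2-methoxyphenyl)ethyl]-5,5'-dimethyl-[1,1'-bi(cyclohexa-1,4-diene)]-3,3',6,6'-tetrone (CNP0293637.0)
Conditions: BCl3, CH2Cl2, −78 to 0 °C; then H2O
Reagents that add atoms: none
Why: BCl3 should chelate between each quinone carbonyl oxygen and the neighbouring isopropoxy oxygen and cleave the secondary alkyl vinylogous ester as 2-chloropropane at low temperature, while the two anisole methyl ethers, which lack a chelating neighbour, remain (Lewis acid ether cleavage).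

**Compound list**

1 | trimethyl(prop-1-yn-1-yl)silane | CC#C[Si](C)(C)C | starting material
2 | 1-(chloromethyl)-2-methoxybenzene | COc1ccccc1CCl | starting material
3 | [3-(trimethylsilyl)prop-2-yn-1-yl]lithium | [Li]CC#C[Si](C)(C)C | intermediate
4 | [4-(2-methoxyphenyl)but-1-yn-1-yl]trimethylsilane | COc1ccccc1CCC#C[Si](C)(C)C | intermediate
5 | 1-(but-3-yn-1-yl)-2-methoxybenzene | COc1ccccc1CCC#C | intermediate
6 | 3,4-di(propan-2-yloxy)cyclobut-3-ene-1,2-dione | CC(C)OC1=C(OC(C)C)C(=O)C1=O | starting material
7 | [4-(2-methoxyphenyl)but-1-yn-1-yl]lithium | [Li]C#CCCc1ccccc1OC | intermediate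
8 | lithium 1-[4-(2-methoxyphenyl)but-1-yn-1-yl]-4-oxo-2,3-di(propan-2-yloxy)cyclobut-2-en-1-olate, racemic | [Li+].[O-]C1(C#CCCc2ccccc2OC)C(OC(C)C)=C(OC(C)C)C1=O | intermediate
9 | 4-[4-(2-methoxyphenyl)but-1-yn-1-yl]-2,3-di(propan-2-yloxy)-4-(trimethylsilyloxy)cyclobut-2-en-1-one, racemic | COc1ccccc1CCC#CC1(O[Si](C)(C)C)C(OC(C)C)=C(OC(C)C)C1=O | intermediate
10 | lithium 4-[4-(2-methoxyphenyl)but-1-yn-1-yl]-1-methyl-2,3-di(propan-2-yloxy)-4-(trimethylsilyloxy)cyclobut-2-en-1-olate, mixture of diastereomers | [Li+].[O-]C1(C)C(OC(C)C)=C(OC(C)C)C1(O[Si](C)(C)C)C#CCCc1ccccc1OC | intermediate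
11 | 4-[4-(2-methoxyphenyl)but-1-yn-1-yl]-3-methyl-2-(propan-2-yloxy)-4-(trimethylsilyloxy)cyclobut-2-en-1-one, racemic | COc1ccccc1CCC#CC1(O[Si](C)(C)C)C(C)=C(OC(C)C)C1=O | intermediate
12 | 4-hydroxy-4-[4-(2-methoxyphenyl)but-1-yn-1-yl]-3-methyl-2-(propan-2-yloxy)cyclobut-2-en-1-one, racemic | COc1ccccc1CCC#CC1(O)C(C)=C(OC(C)C)C1=O | intermediate
13 | 4-[4-(2-methoxyphenyl)but-1-yn-1-yl]-3-methyl-2-(propan-2-yloxy)-4-(tributylstannyloxy)cyclobut-2-en-1-one, racemic | COc1ccccc1CCC#CC1(O[Sn](CCCC)(CCCC)CCCC)C(C)=C(OC(C)C)C1=O | intermediate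
14 | (3E)-8-(2-methoxyphenyl)-3-methyl-2-(propan-2-yloxy)-4-(tributylstannyloxy)octa-1,3-dien-5-yn-1-one | O=C=C(OC(C)C)/C(C)=C(/O[Sn](CCCC)(CCCC)CCCC)C#CCCc1ccccc1OC | intermediate
15 | 2-[2-(2-methoxyphenyl)ethyl]-5-methyl-6-(propan-2-yloxy)-3-(tributylstannyl)cyclohexa-2,5-diene-1,4-dione | CC(C)OC1=C(C)C(=O)C([Sn](CCCC)(CCCC)CCCC)=C(CCc2ccccc2OC)C1=O | intermediate
16 | 2,2'-bis[2-(2-methoxyphenyl)ethyl]-5,5'-dimethyl-4,4'-di(propan-2-yloxy)-[1,1'-bi(cyclohexa-1,4-diene)]-3,3',6,6'-tetrone | CC(C)OC1=C(C)C(=O)C(=C(CCc2ccccc2OC)C1=O)C1=C(CCc2ccccc2OC)C(=O)C(OC(C)C)=C(C)C1=O | intermediate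
17 | 4,4'-dihydroxy-2,2'-bis[2-(2-methoxyphenyl)ethyl]-5,5'-dimethyl-[1,1'-bi(cyclohexa-1,4-diene)]-3,3',6,6'-tetrone (CNP0293637.0) | COc1ccccc1CCC1=C(C2=C(CCc3ccccc3OC)C(=O)C(O)=C(C)C2=O)C(=O)C(C)=C(O)C1=O | target

**Step count and risks**

Total step count: 7. Longest linear sequence: 7 steps (from 1 and 2 to 17; 6 enters at step 3).

Steps most likely to fail:

1. Step 5 (key step). The ketene may close onto the proximal alkyne carbon to give a five-membered ring, O-stannylation may be incomplete, or tin may be lost by protonolysis at 138 °C. The fallback sets out from 12 and returns at 16. It replaces tin transfer by the classical hydrogen-transfer Moore rearrangement and installs the coupling handle afterwards. Thermolysis of free carbinol 12 (p-xylene, 138 °C) should give 2-[2-(2-methoxyphenyl)ethyl]-5-methyl-6-(propan-2-yloxy)cyclohexa-2,5-diene-1,4-dione F1 through the same C1–C6 ring closure. Br2 in CH2Cl2 at 0 °C followed by Et3N (addition–elimination at the only C–H position) should give 3-bromo-2-[2-(2-methoxyphenyl)ethyl]-5-methyl-6-(propan-2-yloxy)cyclohexa-2,5-diene-1,4-dione F2. Pd(PPh3)4 with Me3SnSnMe3 (0.5 equiv) in 1,4-dioxane at 100 °C then stannylates half of F2 in situ and couples it with the other half (Stille coupling), giving 16.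

2. Step 6. Chloro- or protodestannylation may outrun transmetalation, and reductive elimination at the crowded ring–ring bond may be slow. The fallback sets out from 15 and returns at 16. It replaces the oxidative homocoupling by a redox-neutral cross-coupling of two differentiated partners. I2 in CH2Cl2 at 0 °C converts half of 15 by iododestannylation into 3-iodo-2-[2-(2-methoxyphenyl)ethyl]-5-methyl-6-(propan-2-yloxy)cyclohexa-2,5-diene-1,4-dione F3. Stille coupling of F3 with the remaining 15 (Pd2(dba)3, AsPh3, CuI, DMF, 50 °C) should give 16.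

3. Step 4. MeLi may attack silicon instead of the hindered carbonyl group, the trifluoroacetate may ionise sluggishly, or the propargylic C–O bond may ionise during desilylation. The fallback sets out from 6 (with acetylide 7 made from 5 as in step 3) and returns at 12. It reverses the order of the two nucleophiles and differentiates the carbonyl groups through a monoketal. MeLi (THF, −78 °C, aq. NH4Cl) adds to 6 to give 4-hydroxy-4-methyl-2,3-di(propan-2-yloxy)cyclobut-2-en-1-one F4. Treatment with TMSOCH2CH2OTMS and catalytic TMSOTf (CH2Cl2, −78 to 0 °C) ionises the carbinol and traps the alkoxy-stabilised cation as the dioxolane 2-methyl-1-(propan-2-yloxy)-5,8-dioxaspiro[3.4]oct-1-en-3-one F5, whose only free carbonyl group lies next to the methyl-bearing carbon. Acetylide 7 adds there (THF, −78 °C) to give 3-hydroxy-3-[4-(2-methoxyphenyl)but-1-yn-1-yl]-2-methyl-1-(propan-2-yloxy)-5,8-dioxaspiro[3.4]oct-1-ene F6. Mild ketal hydrolysis (aq. oxalic acid, THF, rt) gives 12.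

**Further compounds**

F1 | step 5 | 2-[2-(2-methoxyphenyl)ethyl]-5-methyl-6-(propan-2-yloxy)cyclohexa-2,5-diene-1,4-dione | CC(C)OC1=C(C)C(=O)C=C(CCc2ccccc2OC)C1=O
F2 | step 5 | 3-bromo-2-[2-(2-methoxyphenyl)ethyl]-5-methyl-6-(propan-2-yloxy)cyclohexa-2,5-diene-1,4-dione | CC(C)OC1=C(C)C(=O)C(Br)=C(CCc2ccccc2OC)C1=O
F3 | step 6 | 3-iodo-2-[2-(2-methoxyphenyl)ethyl]-5-methyl-6-(propan-2-yloxy)cyclohexa-2,5-diene-1,4-dione | CC(C)OC1=C(C)C(=O)C(I)=C(CCc2ccccc2OC)C1=O
F4 | step 4 | 4-hydroxy-4-methyl-2,3-di(propan-2-yloxy)cyclobut-2-en-1-one | CC(C)OC1=C(OC(C)C)C(C)(O)C1=O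
F5 | step 4 | 2-methyl-1-(propan-2-yloxy)-5,8-dioxaspiro[3.4]oct-1-en-3-one | CC1=C(OC(C)C)C2(OCCO2)C1=O
F6 | step 4 | 3-hydroxy-3-[4-(2-methoxyphenyl)but-1-yn-1-yl]-2-methyl-1-(propan-2-yloxy)-5,8-dioxaspiro[3.4]oct-1-ene | COc1ccccc1CCC#CC1(O)C(C)=C(OC(C)C)C12OCCO2
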